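The constants of this flask are not in hand, but a ratio of two rates needs none of them.

| setting | delta | flask |
|---|---|---|
| starting material | 0.50 M | 0.50 M |
| second nucleophile | 1.1 equiv | 1.10 equiv |
| gas | 120 mM (held) | 120 mM (held) |
| remark | the very flask that is asked about, followed so far |  |
| time |  | 40 h |

delta run (percent of the starting material charged)

| time / h | other capture product / % | target / % | starting material / % |
|---|---|---|---|
| 0.417 | 3.9 | 35.7 | 22.3 |
| 1.33 | 4.3 | 50.7 | 0.9 |
| 2.50 | 4.7 | 51.0 | 0 |
| 3.00 | 4.3 | 51.2 | 0.1 |
| 5.00 | 4.8 | 50.9 | 0.1 |
| 6.00 | 4.3 | 50.6 | 0 |
| 8.00 | 4.8 | 51.3 | 0 |

(each reading ± 0.3 percentage points)

- the earlier runs were read with a standard deviation of 0.3 percentage points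
- at the start none of the gas is in solution

- share of other capture product in other capture product plus target at 2.0 min
- share of other capture product in other capture product plus target at 40 h
- which of other capture product and target there is more of at 40 h

In the delta run, which is this flask followed to 8.00 h, the starting material is down to 0.9% by 1.33 h, and from 2.50 h on both products stay level within the scatter. Both products appear while starting material disappears, so this reckoning reads them as two captures of one species made from it. Dividing the rate of one capture by the rate of the other then removes time and the unknown amount of that species. From 2.50 h on, other capture product averages 4.58% and target 51.0%. That gives a capture ratio, a selectivity factor taken over the run, the other capture product formed per target formed, of 0.0898. If the other capture is first order in second nucleophile and the target capture does not involve it, this ratio should scale with the equivalents charged.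

This reckoning puts the share at 40 h at 8.24%. At 0.417 h the ratio reads 0.109, so the share at 2.0 min should stand higher, but by an amount the capture ratio does not give.

The forecast reads the same plateau and gives 8.2% (range 7.4% to 9.3%), with target ahead. For 2.0 min it commits to 35% (range 15% to 60%), on the view that “target formation needs dissolved gas, which starts at zero and builds up”.

The flask gives 22.4% at 2.0 min and 8.34% at 40 h, with target ahead, 50.8% against 4.62%. The forecast for 2.0 min stands 13 percentage points too high.

    starting material → intermediate (k = 0.00100 s⁻¹)
    first nucleophile + intermediate → target (k = 0.280 M⁻¹ s⁻¹)
    second nucleophile + intermediate → other capture product (k = 0.00250 M⁻¹ s⁻¹)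
    intermediate → solvolysis product (k = 0.0130 s⁻¹)
    gas ⇌ first nucleophile, rate k5*(csat - [first nucleophile]) (kL = 0.00260 s⁻¹)

The parting lies at the early time, where first nucleophile is still entering from the gas. The run without the drag of the uptake of gas shows 3.94% at 2.0 min instead of 22.4%, and the drag also accounts for part of the later share, 8.34% against 3.89% at 40 h. The capture ratio of 0.0898 read in the delta run is a mean taken over the uptake of gas. In the neighbour flask with 0.440 equiv of second nucleophile instead of 1.10 equiv, target ends at 51.8%, and the ratio scales to 0.0359, a share of 3.47%. The simulation of that flask gives 3.56%.

(The numbers in the tables were generated by integration with made-up constants; scatter was added.)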